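## The problem

Compound 18 is a 5,6,7,8-tetrahydroquinoline: a six-membered carbocycle fused to a pyridine through C4a–C8a, with C5 and C8 as the two pyridine-flanking methylenes. C6 is an all-carbon quaternary centre carrying a 3,4-dimethoxyphenyl group and a 2-(N-methylacetamido)ethyl chain. C6 is the only stereocentre and is (R); nothing else in the molecule can relay chirality to it, so a reagent or catalyst must set it in the step that tells its substituents apart. This is demanding because three of its four substituents are methylene groups (C5, C7 and the chain CH2), and no heteroatom is nearer than three bonds. Reagent choice is limited by the basic, reducible, metal-binding pyridine nitrogen, by the electron-rich veratryl ring and its methyl ethers, and by the tertiary amide, which is best made last. The feature that opens the route is a hidden symmetry at C6: the ring arm C7–C8, ending at pyridine carbon C8a, and the chain CH2–CH2–N are both two-carbon arms. With a carboxyl group on C8 and a carboxyl carbon in place of the chain nitrogen, both become the same propanoate arm, and C6 becomes the prochiral centre of the mirror-symmetric diester 9. Closing the ring between one arm and the halogen-bearing pyridine carbon (the future C8a) then creates carbocycle and stereocentre together, and both auxiliary carboxyl carbons are removable afterwards.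

## Retrosynthesis

**Amide and N-methyl group (18 ⇒ 17 ⇒ 16).** The acetamide N–C(O) bond is cut first, giving secondary amine 17. The N–CH3 bond is not cut as an alkylation, because a methyl halide would also attack the pyridine nitrogen and over-alkylate the amine. Instead the methyl carbon is traced back to the carbonyl carbon of methyl carbamate 16, so one hydride reduction delivers exactly one methyl group. The forward steps only need a chemoselective reduction and a routine acylation.

**Chain C–N bond with excision of one carbon (16 ⇒ 15 ⇒ 14 ⇒ 13).** Carbamate 16 is the alcohol adduct of isocyanate 15, which comes from acyl azide 14 and so from propanoic acid 13 by Curtius rearrangement. The neighbouring option, a two-carbon acid arm turned into the amine by amide reduction, would lose no carbon. It is rejected because only a three-carbon acid arm is identical with what the ring arm can be turned into. The migrating group is a primary alkyl, so no stereochemical demand arises.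

**Carboxyl at C8 and ester protection (13 ⇒ 12 ⇒ 11).** A carboxyl is added back at C8 and both acids are written as tert-butyl esters. C8 is attached to pyridine C8a next to nitrogen, so diacid 12 is a 2-pyridylacetic acid at that position, the one place from which CO2 leaves on mild warming. The same acid treatment that frees it also uncovers the chain acid. Diester 11 has more atoms than 13 but is the direct product of the symmetry-breaking cyclisation.

**Key cut, C8–C8a (11 ⇒ 10 ⇒ 9).** Cutting the bond between C8 and the pyridine gives the acyclic, achiral diester 9 with chlorine at pyridine C2, via its bis(enolate) 10. A cut at C4a–C5 would require electrophilic substitution on a pyridine. Cuts at C5–C6 or C6–C7 would build the quaternary centre during ring closure but leave the chain unrelated to the ring. Only the C8–C8a cut leaves two identical arms on C6 and places the halogen at the pyridine position most reactive towards oxidative addition. The forward reaction must be an enolate arylation that selects one of two enantiotopic arms and does not let the diester condense with itself.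

**Methylene link to the pyridine (9 ⇒ 8 ⇒ 7 ⇒ 4 + 6; 6 from 5).** A hydroxyl is reintroduced on the CH2 between the quaternary carbon and the pyridine, and the pyridine C3–CH bond is cut. Carbinol 7 is the adduct of aldehyde 4 and 2-chloro-3-lithiopyridine 6, made from 2-chloropyridine 5 by ortho-lithiation. The alternative, alkylating a carbanion at the quaternary carbon with a picolyl halide, has no acidifying group to rely on. The price is a deoxygenation through thiocarbonyl derivative 8. It must be a radical process, because a cation at that carbon would draw the aryl group over from the neighbouring quaternary centre and hydrogenolysis would take the chlorine.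

**The two propanoate arms (4 ⇒ 3 ⇒ 1 + 2).** Both bonds from the quaternary carbon to the arms are cut as conjugate additions of arylacetaldehyde 1 to tert-butyl acrylate 2, through mono-adduct 3. The formyl group first acidifies the benzylic position, then serves as the electrophile of the previous paragraph, and ends as ring carbon C5. Compounds 1, 2 and 5 are commercial, and all carbons of 9 are assembled in two C–C bond-forming operations.

## Roads not taken

**Alternative 1:** The pyridine ring is cut at C4a–C8a, C3–C4 and N1–C2 together with the carbocycle. The precursor is the acyclic dinitrile 4-(3,4-dimethoxyphenyl)-4-(prop-2-yn-1-yl)heptanedinitrile (A1), and acetylene (A2) supplies C2 and C3. A chiral indenyl cobalt complex of the (Ind*)Co(cod) type would combine the propargyl alkyne, one of the two enantiotopic cyanoethyl nitriles and A2 in a [2+2+2] cycloaddition. The product is 3-[(6S)-6-(3,4-dimethoxyphenyl)-5,6,7,8-tetrahydroquinolin-6-yl]propanenitrile (A3).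
- Merits: three bonds and both rings form in one operation, no halogenated pyridine is needed, and no carbon at C8 has to be removed later. In bond economy this is the better plan, and it discards one carbon fewer.
- Weak points:
  - The arm selection must be made by a cobalt centre whose chiral information sits on a cyclopentadienyl-type ligand far from C6. Selection between enantiotopic nitriles has much thinner precedent than ligand-controlled bond formation at palladium.
  - Under the pressure of A2 that is needed, the spectator nitrile of A3 can itself take up two molecules of A2 to form a second pyridine, and A2 cyclotrimerises on its own. Chemoselectivity is therefore tied to conversion.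
  - A1 is not easier to reach than 9: its propargyl group must be built at a neopentyl position by two one-carbon homologations of a formyl precursor.
  - The surviving nitrile still needs hydration, Hofmann degradation, N-methylation and acetylation, so the endgame is no shorter.
- Comparison: the chosen plan sets against the better bond economy elementary steps at palladium that are individually well understood, a large pool of chiral bisphosphines, and a cyclisation that cannot over-react because 9 contains a single C–Cl bond.

**Alternative 2:** The cut is C5–C6. The substrate is ethyl (2E)-3-(3,4-dimethoxyphenyl)-5-(3-formylpyridin-2-yl)pent-2-enoate (A4). A chiral triazolium-derived carbene turns the aldehyde into an acyl anion equivalent that adds to the β-carbon of the enoate (Stetter reaction). The product is ethyl 2-[(6R)-6-(3,4-dimethoxyphenyl)-5-oxo-5,6,7,8-tetrahydroquinolin-6-yl]acetate (A5).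
- Merits: enantioselective intramolecular Stetter reactions that create quaternary centres from β,β-disubstituted acceptors are established, so the stereo-defining event is better precedented than step 5. The catalyst is metal-free. The acetate arm of A5 already has the right length, so the chain nitrogen can come from an N-methyl amide and its reduction without excising a carbon.
- Weak points:
  - The acceptor in A4 is a β-aryl-β-alkyl enoate conjugated to an electron-rich veratryl ring, at the unreactive end of the acceptor scale.
  - The enantiomer formed depends on olefin geometry, and the trisubstituted enoate of A4 comes from olefination of an aryl ketone, which rarely gives a single isomer.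
  - A5 keeps a C5 carbonyl flanked by the quaternary centre and the pyridine. Removing it needs reduction and radical deoxygenation, or a forcing Wolff–Kishner reaction, on a late enantioenriched intermediate, and ketone and ester together complicate the hydride steps.
  - The aldehyde of A4 must be carried masked through the enoate construction.
- Comparison: Alternative 2 is ahead in precedent for the asymmetric step. The chosen plan sets against this an achiral precursor with no geometry issue, a surplus group (the C8 carboxyl) that leaves in the same operation as ester cleavage, and a shorter endgame (four steps against about six).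

**Alternative 3:** The cut is C7=C8. The precursor is the triene 3-[2-(3,4-dimethoxyphenyl)-2-ethenylbut-3-en-1-yl]-2-ethenylpyridine (A6). A chiral hexavalent molybdenum alkylidene of the Mo(NAr)(CHCMe2Ph)(diolate) type would join the 2-vinyl group of the pyridine with one of the two enantiotopic vinyl groups on C6 by ring-closing metathesis. The product is (6R)-6-(3,4-dimethoxyphenyl)-6-ethenyl-5,6-dihydroquinoline (A7).
- Merits: desymmetrising ring-closing metathesis is a proven way to set quaternary carbon stereocentres. Only a volatile two-carbon olefin is lost, and the residual vinyl group of A7 already is the two-carbon chain. In atom economy and in precedent for the enantioselective event this road is superior.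
- Weak points:
  - The basic nitrogen of a 2-vinylpyridine binds the Lewis-acidic molybdenum centre, and the alkylidene formed at that vinyl group is N-chelated and turns over poorly. Masking the nitrogen with acid is not compatible with the aryloxide ligands.
  - A6 needs two vinyl groups on a benzylic quaternary carbon next to a picolyl group, for which no short construction exists.
  - A7 has a ring alkene conjugated to the pyridine and a neopentyl-type vinyl group. The chain needs anti-Markovnikov functionalisation of the vinyl group while the ring alkene is saturated, and hydroboration has no clear preference between them.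
- Comparison: the chosen plan sets against the better atom economy that the pyridine nitrogen is an asset (it activates the C–Cl bond and later the decarboxylation), that 9 is made in four conventional steps, and that the endgame never has to tell two alkenes apart.

Key step: step 5

## Remarks before the steps

- The sense of induction of DTBM-SEGPHOS in step 5 cannot be derived from precedent. The ligand enantiomer that favours (6R)-11 is chosen by trial.
- The CIP descriptor at C6 changes from R (11, 12) to S (13, 14) and back to R (15–18) only because the priorities of the arms change. The spatial arrangement is the same throughout.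
- Quinoline numbering is used for ring atoms from step 5 onwards; the future C6 is C4 of the heptanedioate chain in 4–10.

## Route

Step 1
Reactants: 1 (3,4-dimethoxyphenyl)acetaldehyde; 2 tert-butyl acrylate (2.3 equiv)
Product: 4 di-tert-butyl 4-(3,4-dimethoxyphenyl)-4-formylheptanedioate, via mono-adduct 3 (not isolated)
Conditions: KOt-Bu (0.15 equiv), t-BuOH–THF, 0 → 25 °C, slow addition of 1; AcOH quench
Reagents that add atoms: none
Why: Base-catalysed double Michael addition: the α-aryl aldehyde enolate adds to the acrylate, and mono-adduct 3, which still has an acidic benzylic α-hydrogen, adds a second time to give the non-enolisable quaternary aldehyde 4. Slow addition of 1 into excess acrylate keeps free aldehyde low so that conjugate addition outruns self-aldol condensation, and tert-butoxide in tert-butanol cannot transesterify the tert-butyl esters.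

Step 2
Reactants: 5 2-chloropyridine (1.3 equiv); 4 di-tert-butyl 4-(3,4-dimethoxyphenyl)-4-formylheptanedioate
Product: 7 di-tert-butyl 4-[(2-chloropyridin-3-yl)(hydroxy)methyl]-4-(3,4-dimethoxyphenyl)heptanedioate (racemic at the carbinol carbon), via 2-chloro-3-lithiopyridine 6 (not isolated)
Conditions: LiN(i-Pr)2 (1.2 equiv), THF, −78 °C; then 4, −78 °C; AcOH–THF quench at −78 °C
Reagents that add atoms: none
Why: Directed ortho-lithiation of 2-chloropyridine by LiN(i-Pr)2 at −78 °C is selective for C3, and the aryllithium undergoes 1,2-addition to the aldehyde, which is far more electrophilic than the tert-butyl esters and has no α-hydrogen. A slight excess of 5 over the amide leaves no free base for the ester α-hydrogens, and protonation at −78 °C prevents lactonisation of the alkoxide onto an ester arm; the carbinol centre is racemic and is removed in step 4.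

Step 3
Reactants: 7 di-tert-butyl 4-[(2-chloropyridin-3-yl)(hydroxy)methyl]-4-(3,4-dimethoxyphenyl)heptanedioate
Product: 8 di-tert-butyl 4-{(2-chloropyridin-3-yl)[(1H-imidazol-1-ylcarbonothioyl)oxy]methyl}-4-(3,4-dimethoxyphenyl)heptanedioate (racemic)
Conditions: 1,1'-thiocarbonyldiimidazole (2 equiv), DMAP (0.2 equiv), ClCH2CH2Cl, 80 °C
Reagents that add atoms: 1,1'-thiocarbonyldiimidazole, S=C(n1ccnc1)n1ccnc1
Why: Thioacylation of the secondary alcohol under DMAP catalysis gives the Barton–McCombie substrate without generating an alkoxide, so the ester arms and the C–Cl bond are untouched.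

Step 4
Reactants: 8 di-tert-butyl 4-{(2-chloropyridin-3-yl)[(1H-imidazol-1-ylcarbonothioyl)oxy]methyl}-4-(3,4-dimethoxyphenyl)heptanedioate
Product: 9 di-tert-butyl 4-[(2-chloropyridin-3-yl)methyl]-4-(3,4-dimethoxyphenyl)heptanedioate (achiral)
Conditions: Bu3SnH (1.5 equiv), AIBN (0.2 equiv), toluene, 110 °C, slow addition
Reagents that add atoms: none
Why: Barton–McCombie deoxygenation: the Bu3Sn radical adds to sulfur, the C–O bond fragments to a pyridyl-stabilised benzylic radical, and hydrogen transfer from Bu3SnH gives the methylene. A radical path is chosen because a cation here would trigger a 1,2-aryl shift from the quaternary centre and hydrogenolysis would remove chlorine; the radical has no β-hydrogen to lose and the pyridyl C–Cl bond is inert to tin radicals. Removing the carbinol centre restores the mirror symmetry needed in step 5.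

Step 5
Reactants: 9 di-tert-butyl 4-[(2-chloropyridin-3-yl)methyl]-4-(3,4-dimethoxyphenyl)heptanedioate
Product: 11 tert-butyl (6R,8RS)-6-[3-(tert-butoxy)-3-oxopropyl]-6-(3,4-dimethoxyphenyl)-5,6,7,8-tetrahydroquinoline-8-carboxylate, via dilithium bis(enolate) 10 (not isolated)
Conditions: LiN(SiMe3)2 (3.2 equiv), toluene–THF, −78 °C, 9 added to the base; then Pd2(dba)3 (2.5 mol %), DTBM-SEGPHOS (6 mol %, the enantiomer that delivers 6R), −78 → 25 °C; AcOH quench at −78 °C
Reagents that add atoms: none
Why: Proposed new method: Double deprotonation at −78 °C converts both ester arms of 9 into lithium enolates (10), which removes every electrophilic carbonyl and so shuts down Dieckmann condensation; zerovalent palladium then inserts into the activated C2–Cl bond of the pyridine, one enolate arm displaces chloride at divalent palladium to give a C-bound enolate in a seven-membered palladacycle, and reductive elimination forms C8–C8a. The closest known reaction types are the palladium-catalysed α-arylation of tert-butyl ester lithium enolates with heteroaryl halides, its racemic intramolecular form, and enantioselective desymmetrising intramolecular α-arylations of prochiral 1,3-dicarbonyl compounds; what is new is arm selection in a diester whose prochiral carbon is β to the reacting enolate carbon. The six-membered carbocycle closes by C(sp2)–C(sp3) reductive elimination from the palladacycle, the CH2–C6–CH2 tether holding the enolate carbon within reach of C8a. C6 becomes stereogenic when one arm is bound; because both arms are enolates, the choice is made by the chiral bisphosphine on palladium, which should prefer the palladacycle in which the veratryl group on ring carbon C6 sits pseudo-equatorial and away from the 3,5-di-tert-butyl-4-methoxyphenyl walls of the ligand. C8 is formed without control and is deprotonated in situ as a 2-pyridylacetate enolate, which is harmless because this centre is erased in step 6. The step needs arm selectivity (ligand), arylation over condensation (full enolisation, tert-butyl esters, excess base so that no half-enolised diester exists) and suppression of the uncatalysed SNAr closure (low temperature, aggregated lithium enolates in toluene).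

Step 6
Reactants: 11 tert-butyl (6R,8RS)-6-[3-(tert-butoxy)-3-oxopropyl]-6-(3,4-dimethoxyphenyl)-5,6,7,8-tetrahydroquinoline-8-carboxylate
Product: 13 3-[(6S)-6-(3,4-dimethoxyphenyl)-5,6,7,8-tetrahydroquinolin-6-yl]propanoic acid, via diacid 12 (not isolated)
Conditions: CF3CO2H–CH2Cl2 (1:1), 25 °C; evaporate; then aqueous NaOAc–AcOH buffer (pH 5)–1,4-dioxane, 80 °C
Reagents that add atoms: none
Why: Acidolysis cleaves both tert-butyl esters with loss of isobutene; at pH 5 the 8-carboxylic acid of 12, a 2-pyridylacetic acid, loses CO2 through its N-protonated carboxylate and the resulting enamine tautomerises, whereas the propanoic acid arm is stable. The uncontrolled C8 stereocentre disappears and the quaternary C6 is unaffected.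

Step 7
Reactants: 13 3-[(6S)-6-(3,4-dimethoxyphenyl)-5,6,7,8-tetrahydroquinolin-6-yl]propanoic acid
Product: 16 methyl N-{2-[(6R)-6-(3,4-dimethoxyphenyl)-5,6,7,8-tetrahydroquinolin-6-yl]ethyl}carbamate, via acyl azide 14 (not isolated), via isocyanate 15 (not isolated)
Conditions: (PhO)2P(O)N3 (1.1 equiv), Et3N (1.2 equiv), toluene, 25 → 90 °C; then MeOH, 70 °C
Reagents that add atoms: diphenylphosphoryl azide, O=P(N=[N+]=[N-])(Oc1ccccc1)Oc1ccccc1; methanol, CO
Why: Curtius rearrangement: the phosphoryl azide converts the acid into acyl azide 14, which loses N2 on heating with 1,2-shift of the primary alkyl group to give isocyanate 15, and methanol adds to give the carbamate. The chain is shortened by one carbon to the required two-carbon link and the stereocentre is not involved.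

Step 8
Reactants: 16 methyl N-{2-[(6R)-6-(3,4-dimethoxyphenyl)-5,6,7,8-tetrahydroquinolin-6-yl]ethyl}carbamate
Product: 17 2-[(6R)-6-(3,4-dimethoxyphenyl)-5,6,7,8-tetrahydroquinolin-6-yl]-N-methylethan-1-amine
Conditions: LiAlH4 (3 equiv), THF, 65 °C; aqueous NaOH work-up
Reagents that add atoms: none
Why: LiAlH4 reduces the methyl carbamate to the N-methylamine, so the carbamate carbonyl carbon becomes the N-methyl group and no alkylating agent that could quaternise the pyridine is needed.

Step 9
Reactants: 17 2-[(6R)-6-(3,4-dimethoxyphenyl)-5,6,7,8-tetrahydroquinolin-6-yl]-N-methylethan-1-amine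
Product: 18 N-{2-[(6R)-6-(3,4-dimethoxyphenyl)-5,6,7,8-tetrahydroquinolin-6-yl]ethyl}-N-methylacetamide
Conditions: Ac2O (1.5 equiv), Et3N, CH2Cl2, 0 → 25 °C
Reagents that add atoms: acetic anhydride, CC(=O)OC(C)=O
Why: N-Acetylation of the secondary amine; the pyridine nitrogen is only transiently acylated and the veratryl ring does not react under these conditions.

## Compound list

1 | (3,4-dimethoxyphenyl)acetaldehyde | O=CCc1ccc(OC)c(OC)c1 | starting material
2 | tert-butyl acrylate | C=CC(=O)OC(C)(C)C | starting material
3 | tert-butyl 4-(3,4-dimethoxyphenyl)-5-oxopentanoate (racemic mono-adduct) | O=CC(CCC(=O)OC(C)(C)C)c1ccc(OC)c(OC)c1 | intermediate (not isolated)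
4 | di-tert-butyl 4-(3,4-dimethoxyphenyl)-4-formylheptanedioate | O=CC(CCC(=O)OC(C)(C)C)(CCC(=O)OC(C)(C)C)c1ccc(OC)c(OC)c1 | intermediate
5 | 2-chloropyridine | Clc1ccccn1 | starting material
6 | 2-chloro-3-lithiopyridine | [Li]c1cccnc1Cl | intermediate (not isolated)
7 | di-tert-butyl 4-[(2-chloropyridin-3-yl)(hydroxy)methyl]-4-(3,4-dimethoxyphenyl)heptanedioate (racemic) | CC(C)(C)OC(=O)CCC(CCC(=O)OC(C)(C)C)(C(O)c1cccnc1Cl)c1ccc(OC)c(OC)c1 | intermediate
8 | di-tert-butyl 4-{(2-chloropyridin-3-yl)[(1H-imidazol-1-ylcarbonothioyl)oxy]methyl}-4-(3,4-dimethoxyphenyl)heptanedioate (racemic) | CC(C)(C)OC(=O)CCC(CCC(=O)OC(C)(C)C)(C(OC(=S)n1ccnc1)c1cccnc1Cl)c1ccc(OC)c(OC)c1 | intermediate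
9 | di-tert-butyl 4-[(2-chloropyridin-3-yl)methyl]-4-(3,4-dimethoxyphenyl)heptanedioate (achiral) | CC(C)(C)OC(=O)CCC(CCC(=O)OC(C)(C)C)(Cc1cccnc1Cl)c1ccc(OC)c(OC)c1 | intermediate
10 | dilithium bis(enolate) of 9 (enolate geometry undefined) | CC(C)(C)OC(O[Li])=CCC(CC=C(O[Li])OC(C)(C)C)(Cc1cccnc1Cl)c1ccc(OC)c(OC)c1 | intermediate (not isolated)
11 | tert-butyl (6R,8RS)-6-[3-(tert-butoxy)-3-oxopropyl]-6-(3,4-dimethoxyphenyl)-5,6,7,8-tetrahydroquinoline-8-carboxylate | COc1ccc([C@]2(CCC(=O)OC(C)(C)C)CC(C(=O)OC(C)(C)C)c3ncccc3C2)cc1OC | intermediate
12 | (6R,8RS)-6-(2-carboxyethyl)-6-(3,4-dimethoxyphenyl)-5,6,7,8-tetrahydroquinoline-8-carboxylic acid | COc1ccc([C@]2(CCC(=O)O)CC(C(=O)O)c3ncccc3C2)cc1OC | intermediate (not isolated)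
13 | 3-[(6S)-6-(3,4-dimethoxyphenyl)-5,6,7,8-tetrahydroquinolin-6-yl]propanoic acid | COc1ccc([C@]2(CCC(=O)O)CCc3ncccc3C2)cc1OC | intermediate
14 | 3-[(6S)-6-(3,4-dimethoxyphenyl)-5,6,7,8-tetrahydroquinolin-6-yl]propanoyl azide | COc1ccc([C@]2(CCC(=O)N=[N+]=[N-])CCc3ncccc3C2)cc1OC | intermediate (not isolated)
15 | (6R)-6-(3,4-dimethoxyphenyl)-6-(2-isocyanatoethyl)-5,6,7,8-tetrahydroquinoline | COc1ccc([C@]2(CCN=C=O)CCc3ncccc3C2)cc1OC | intermediate (not isolated)
16 | methyl N-{2-[(6R)-6-(3,4-dimethoxyphenyl)-5,6,7,8-tetrahydroquinolin-6-yl]ethyl}carbamate | COc1ccc([C@]2(CCNC(=O)OC)CCc3ncccc3C2)cc1OC | intermediate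
17 | 2-[(6R)-6-(3,4-dimethoxyphenyl)-5,6,7,8-tetrahydroquinolin-6-yl]-N-methylethan-1-amine | COc1ccc([C@]2(CCNC)CCc3ncccc3C2)cc1OC | intermediate
18 | N-{2-[(6R)-6-(3,4-dimethoxyphenyl)-5,6,7,8-tetrahydroquinolin-6-yl]ethyl}-N-methylacetamide | COc1ccc([C@]2(CCN(C)C(C)=O)CCc3ncccc3C2)cc1OC | target

## Step count and least certain steps

Total step count: 9. Longest linear sequence: 9 steps (1 → 18); 2 and 5 enter as purchased building blocks.

**Step 5 (key step, proposed new method).**
- What may go wrong: weak discrimination between the two enolate arms is the most likely failure, because the diastereomeric palladacycles differ only in how the veratryl group and the spectator arm sit on C6, two atoms from the metal. Further risks are erosion of selectivity by uncatalysed SNAr ring closure, return of Dieckmann condensation if double enolisation is incomplete, β-hydride elimination from the palladium enolate with hydrodechlorination, and C–N coupling of the excess silylamide.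
- Fallback (known chemistry), from 9 back to 13: 9 is cyclised without stereocontrol under the same base protocol with Pd2(dba)3 and P(t-Bu)3, an established intramolecular ester enolate arylation. This should give tert-butyl (6RS,8RS)-6-[3-(tert-butoxy)-3-oxopropyl]-6-(3,4-dimethoxyphenyl)-5,6,7,8-tetrahydroquinoline-8-carboxylate F1. Acidolysis and decarboxylation as in step 6 pass through (6RS,8RS)-6-(2-carboxyethyl)-6-(3,4-dimethoxyphenyl)-5,6,7,8-tetrahydroquinoline-8-carboxylic acid F2, not isolated, to 3-[(6RS)-6-(3,4-dimethoxyphenyl)-5,6,7,8-tetrahydroquinolin-6-yl]propanoic acid F3. Preparative chromatography of F3 on a chiral stationary phase gives 13, where the route resumes, at the cost of half the material.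

**Step 1.**
- What may go wrong: self-aldol condensation and oligomerisation of the enolisable arylacetaldehyde may outrun conjugate addition, or the reaction may stall at mono-addition.
- Fallback, from 1 back to 4: the two additions are separated. Compound 1 is condensed with pyrrolidine (toluene, molecular sieves) to 1-[(E)-2-(3,4-dimethoxyphenyl)ethenyl]pyrrolidine F4. Stork enamine addition of F4 to 2 (MeCN, 80 °C) and hydrolysis with aqueous AcOH give 3, now isolated. Compound 3, which can no longer form a condensation-prone enal, is treated with 2 and catalytic KOt-Bu to give 4.

**Step 2.**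
- What may go wrong: proton transfer from the ester α-positions to the aryllithium, lactonisation of the lithium alkoxide onto an ester arm on warming, and loss of LiCl from 6 to a pyridyne above about −60 °C.
- Fallback, from 4 back to 7: a Nozaki–Hiyama–Kishi coupling of 4 with commercial 2-chloro-3-iodopyridine (CrCl2, 4 equiv; NiCl2, 2 mol %; DMF, 25 °C). The non-basic arylchromium adds only to the aldehyde and gives a chromium alkoxide that does not lactonise. This fallback makes no compound outside the compound list (none, F0).

**Step 3.**
- What may go wrong: slow thioacylation of the neopentyl-type secondary alcohol, with decomposition on prolonged heating.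
- Fallback, from 4 and 6 back to 9: the lithium alkoxide formed in the addition of step 2 is not protonated but captured at −78 → 0 °C with CS2 and then MeI. This gives di-tert-butyl 4-{(2-chloropyridin-3-yl)[(methylsulfanylcarbonothioyl)oxy]methyl}-4-(3,4-dimethoxyphenyl)heptanedioate F5. Capture by the small CS2 is less sensitive to hindrance and removes the alkoxide before it can lactonise. F5 is reduced with Bu3SnH and AIBN as in step 4 to 9.

**Step 8.**
- What may go wrong: hydride addition to the pyridine ring, and incomplete reduction or C–N cleavage of the carbamate giving the primary amine.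
- Fallback, from 13 back to 18: the Curtius rearrangement of step 7 is run to isocyanate 15, the solvent is removed and MeMgBr (3 equiv, THF, −78 → 0 °C) is added. This should give N-{2-[(6R)-6-(3,4-dimethoxyphenyl)-5,6,7,8-tetrahydroquinolin-6-yl]ethyl}acetamide F6. Deprotonation with NaH and methylation with MeI (1.05 equiv, THF, 0 °C) gives 18; the amide anion reacts far faster than the hindered neutral pyridine nitrogen.

## Further compounds

F1 | step 5 | tert-butyl (6RS,8RS)-6-[3-(tert-butoxy)-3-oxopropyl]-6-(3,4-dimethoxyphenyl)-5,6,7,8-tetrahydroquinoline-8-carboxylate | COc1ccc(C2(CCC(=O)OC(C)(C)C)CC(C(=O)OC(C)(C)C)c3ncccc3C2)cc1OC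
F2 | step 5 | (6RS,8RS)-6-(2-carboxyethyl)-6-(3,4-dimethoxyphenyl)-5,6,7,8-tetrahydroquinoline-8-carboxylic acid | COc1ccc(C2(CCC(=O)O)CC(C(=O)O)c3ncccc3C2)cc1OC
F3 | step 5 | 3-[(6RS)-6-(3,4-dimethoxyphenyl)-5,6,7,8-tetrahydroquinolin-6-yl]propanoic acid | COc1ccc(C2(CCC(=O)O)CCc3ncccc3C2)cc1OC
F4 | step 1 | 1-[(E)-2-(3,4-dimethoxyphenyl)ethenyl]pyrrolidine | COc1ccc(/C=C/N2CCCC2)cc1OC
F0 | step 2 | none | none
F5 | step 3 | di-tert-butyl 4-{(2-chloropyridin-3-yl)[(methylsulfanylcarbonothioyl)oxy]methyl}-4-(3,4-dimethoxyphenyl)heptanedioate (racemic) | CSC(=S)OC(c1cccnc1Cl)C(CCC(=O)OC(C)(C)C)(CCC(=O)OC(C)(C)C)c1ccc(OC)c(OC)c1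
F6 | step 8 | N-{2-[(6R)-6-(3,4-dimethoxyphenyl)-5,6,7,8-tetrahydroquinolin-6-yl]ethyl}acetamide | COc1ccc([C@]2(CCNC(C)=O)CCc3ncccc3C2)cc1OC
A1 | alternative 1 | 4-(3,4-dimethoxyphenyl)-4-(prop-2-yn-1-yl)heptanedinitrile | N#CCCC(CC#C)(CCC#N)c1ccc(OC)c(OC)c1
A2 | alternative 1 | acetylene | C#C
A3 | alternative 1 | 3-[(6S)-6-(3,4-dimethoxyphenyl)-5,6,7,8-tetrahydroquinolin-6-yl]propanenitrile | COc1ccc([C@]2(CCC#N)CCc3ncccc3C2)cc1OC
A4 | alternative 2 | ethyl (2E)-3-(3,4-dimethoxyphenyl)-5-(3-formylpyridin-2-yl)pent-2-enoate | CCOC(=O)/C=C(\CCc1ncccc1C=O)c1ccc(OC)c(OC)c1
A5 | alternative 2 | ethyl 2-[(6R)-6-(3,4-dimethoxyphenyl)-5-oxo-5,6,7,8-tetrahydroquinolin-6-yl]acetate | COc1ccc([C@]2(CC(=O)OCC)CCc3ncccc3C2=O)cc1OC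
A6 | alternative 3 | 3-[2-(3,4-dimethoxyphenyl)-2-ethenylbut-3-en-1-yl]-2-ethenylpyridine | C=CC(C=C)(Cc1cccnc1C=C)c1ccc(OC)c(OC)c1
A7 | alternative 3 | (6R)-6-(3,4-dimethoxyphenyl)-6-ethenyl-5,6-dihydroquinoline | COc1ccc([C@]2(C=C)C=Cc3ncccc3C2)cc1OC
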